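## Retrosynthetic overview

1. Ring atoms are called C1 (the ring alkene carbon bearing CH3), C2 (=CH), C3 and C4 (CH2), C5 (CHCH3) and C6 (quaternary). The side chain is cut at the C(sp3)–C(sp2) bond beside its second alkene, giving a ring-bearing (E)-iodoalkene and a butenolide-bearing alkylzinc (Negishi coupling); the butenolide ring is bought as 4-bromofuran-2(5H)-one.
2. The iodoalkene goes back, through alkyne methylalumination and an enone → enol triflate → methyl sequence, to (5R,6R)-6-(2-hydroxyethyl)-5,6-dimethylcyclohex-2-en-1-one.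
3. Enabling feature: in the six-membered carbocycle, C1 and C3 are 1,3-related across C2 and can be a ketone and an aldehyde carbon linked through C6–C5 (a 1,5-dicarbonyl). C6 is quaternary, so the C1 ketone can enolise only toward C2. C6 also carries a two-carbon arm whose oxygen can be tied to C1 as a 4,5-dihydrofuran, a temporary ring that locks the geometry of the tetrasubstituted C1=C6 enol ether.
4. Key step: enantioselective oxadiene Diels–Alder reaction of crotonaldehyde with 2,3-dimethyl-4,5-dihydrofuran (C5–C6 bond, both stereocentres), then in the same flask acid unravelling of the bicyclic ketal and aldol condensation (C2–C3 bond).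
5. Ring order: dihydrofuran (temporary) → dihydropyran of the cycloadduct (temporary) → cyclohexenone, formed as both oxygen rings open; the butenolide ring is attached in the chain fragment before the final coupling.

Key step: step 3

Assumption: the catalyst [Cr(L)Cl] of step 3, whose ligand L is built on cis-1-aminoindan-2-ol, is taken to be the enantiomer that leaves the Re face of the β-carbon of bound (E)-crotonaldehyde open to the enol ether.

## Route

Step 1
Reactants: 1 3-acetyloxolan-2-one (α-acetyl-γ-butyrolactone)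
Product: 2 rac-3-acetyl-3-methyloxolan-2-one
Conditions: MeI, K2CO3, acetone, reflux
Reagents that add atoms: iodomethane, CI
Why: C-alkylation of the stabilised enolate of the β-keto lactone (enolate alkylation) should give the methylated lactone; the new quaternary centre is racemic and is erased in step 2.

Step 2
Reactants: 2 rac-3-acetyl-3-methyloxolan-2-one
Product: 5 2,3-dimethyl-4,5-dihydrofuran, via keto acid 3 (not isolated), via hydroxy ketone 4 (not isolated)
Conditions: 5 % aq H3PO4, reflux; then slow distillation from cat. TsOH, distillate dried over K2CO3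
Reagents that add atoms: none
Why: Acid hydrolysis of the β-keto lactone, decarboxylation and cyclodehydration of the γ-hydroxy ketone (the established route from 2-acetylbutyrolactones to 2-alkyl-4,5-dihydrofurans) should give the achiral, endocyclic tetrasubstituted enol ether, which is the thermodynamic isomer.

Step 3
Reactants: 5 2,3-dimethyl-4,5-dihydrofuran (3 equiv); 6 (E)-but-2-enal (crotonaldehyde)
Product: 10 (5R,6R)-6-(2-hydroxyethyl)-5,6-dimethylcyclohex-2-en-1-one, via bicyclic ketal 7 (not isolated), via keto aldehyde 8 (not isolated), via aldol 9 (not isolated)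
Conditions: [Cr(L)Cl] (5 mol %, the enantiomer that delivers (5R,6R)-10; L = dianion of 2-(1-adamantyl)-6-[(cis-2-hydroxy-2,3-dihydro-1H-inden-1-yl)iminomethyl]-4-methylphenol; trivalent chromium), 4 Å MS, neat, 0 → 23 °C; then THF, 1 M aq HCl, 23 → 45 °C, same flask
Reagents that add atoms: water, O
Why: Proposed new method: the chromium-bound s-cis enal 6 should act as a 1-oxadiene and the electron-rich enol ether 5 as dienophile in an inverse-electron-demand hetero-Diels–Alder reaction that forms the C5–C6 bond together with a temporary C1–O bond (closest known reaction type: the same [Cr(L)Cl] catalysis of (E)-enals with ethyl vinyl ether; the untested element is a tetrasubstituted cyclic enol ether that creates a quaternary carbon, and a stepwise Mukaiyama–Michael addition followed by ring closure would lead to the same ketal 7). Aqueous acid in the same flask should then ionise the ketal of 7 at its enol oxygen and let water add to the cyclic oxocarbenium ion, which gives the δ-keto aldehyde 8 with a ketone oxygen that comes from water; the methyl ketone can enolise only toward C2 because C6 is quaternary, so that aldol addition to the aldehyde carbon C3 (C2–C3 bond, aldol 9) and loss of water, which carries off the former carbonyl oxygen of 6, give enone 10. Ring closures: the dihydropyran ring of 7 by a concerted, asynchronous [4+2] cycloaddition and the carbocycle by a 6-(enolendo)-exo-trig aldol condensation, while both oxygen rings open. C5 is set by the catalyst, which differentiates the faces of the β-carbon of 6 (Re face needed), and C6 is set relative to C5 by the endo transition state, in which the ring oxygen and ring CH2 of 5 lie under the oxadiene, so that the two-carbon arm ends up cis and the C6 methyl trans to the C5 methyl; the ring of 5 locks the enol ether geometry, so this relation cannot leak through E/Z isomers. The step needs face selectivity, endo over exo selectivity and a single direction of aldolisation: the first rests on the chiral Lewis acid, the second on the usual alkoxy-endo preference of oxadiene cycloadditions, the third on the blocked C6.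

Step 4
Reactants: 10 (5R,6R)-6-(2-hydroxyethyl)-5,6-dimethylcyclohex-2-en-1-one
Product: 11 (5R,6R)-6-{2-[(tert-butyldimethylsilyl)oxy]ethyl}-5,6-dimethylcyclohex-2-en-1-one
Conditions: TBSCl, imidazole, CH2Cl2, 23 °C
Reagents that add atoms: tert-butyldimethylsilyl chloride, CC(C)(C)[Si](C)(C)Cl
Why: Silylation of the primary alcohol (silyl ether protection) removes the only acidic proton before the enolate chemistry of step 5 and touches no stereocentre.

Step 5
Reactants: 11 (5R,6R)-6-{2-[(tert-butyldimethylsilyl)oxy]ethyl}-5,6-dimethylcyclohex-2-en-1-one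
Product: 13 (5R,6R)-6-{2-[(tert-butyldimethylsilyl)oxy]ethyl}-5,6-dimethylcyclohex-1-en-1-yl trifluoromethanesulfonate, via lithium enolate 12 (not isolated)
Conditions: LiBH(s-Bu)3, THF, −78 °C; then PhNTf2, −78 → 0 °C
Reagents that add atoms: N-phenylbis(trifluoromethanesulfonimide), O=S(=O)(N(c1ccccc1)S(=O)(=O)C(F)(F)F)C(F)(F)F
Why: Conjugate (1,4) hydride reduction of the β-unsubstituted cyclohexenone by the bulky borohydride should give the regiodefined enolate, which is trapped on oxygen as the enol triflate (reductive enolate triflation); C6 is quaternary, so the double bond can only sit at C1=C2.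

Step 6
Reactants: 13 (5R,6R)-6-{2-[(tert-butyldimethylsilyl)oxy]ethyl}-5,6-dimethylcyclohex-1-en-1-yl trifluoromethanesulfonate
Product: 14 tert-butyldimethyl{2-[(1R,6R)-1,2,6-trimethylcyclohex-2-en-1-yl]ethoxy}silane
Conditions: MeMgBr, Fe(acac)3 (5 mol %), THF/NMP, −30 → 0 °C
Reagents that add atoms: methylmagnesium bromide, C[Mg]Br
Why: Iron-catalysed cross-coupling of the alkenyl triflate with the methyl Grignard reagent (Kumada-type coupling) should install the C1 methyl with the double bond where the target has it; the methyl group has no β-hydrogen, so reduction cannot compete.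

Step 7
Reactants: 14 tert-butyldimethyl{2-[(1R,6R)-1,2,6-trimethylcyclohex-2-en-1-yl]ethoxy}silane
Product: 15 (5R,6R)-6-(2-bromoethyl)-1,5,6-trimethylcyclohex-1-ene
Conditions: Ph3PBr2, CH2Cl2, 23 °C
Reagents that add atoms: triphenylphosphine dibromide, BrP(Br)(c1ccccc1)(c1ccccc1)c1ccccc1
Why: Triphenylphosphine dibromide is known to turn primary tert-butyldimethylsilyl ethers directly into bromides by SN2 displacement of the activated oxygen (Appel-type bromination), which saves a separate deprotection and leaves the alkene and both stereocentres alone.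

Step 8
Reactants: 15 (5R,6R)-6-(2-bromoethyl)-1,5,6-trimethylcyclohex-1-ene
Product: 16 (5R,6R)-6-(but-3-yn-1-yl)-1,5,6-trimethylcyclohex-1-ene
Conditions: LiC≡CH·H2NCH2CH2NH2, DMSO, 23 °C
Reagents that add atoms: lithium acetylide (ethylenediamine complex), [Li]C#C
Why: SN2 displacement of the unhindered primary bromide by acetylide in a dipolar aprotic solvent (acetylide alkylation) should give the terminal alkyne.

Step 9
Reactants: 16 (5R,6R)-6-(but-3-yn-1-yl)-1,5,6-trimethylcyclohex-1-ene
Product: 18 (5R,6R)-6-[(3E)-4-iodo-3-methylbut-3-en-1-yl]-1,5,6-trimethylcyclohex-1-ene, via alkenylalane 17 (not isolated)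
Conditions: Me3Al, Cp2ZrCl2 (0.25 equiv), CH2Cl2, 0 → 23 °C; then I2, THF, −30 → 0 °C
Reagents that add atoms: trimethylaluminium, C[Al](C)C; iodine, II
Why: Zirconium-catalysed syn-methylalumination of the terminal alkyne (Negishi carboalumination) places methyl on the internal and aluminium on the terminal carbon, and iodinolysis with retention should give the (E)-iodoalkene; the trisubstituted ring alkene does not react.

Step 10
Reactants: 19 tert-butyl(but-3-yn-1-yloxy)dimethylsilane
Product: 22 (3E)-6-[(tert-butyldimethylsilyl)oxy]-4-methylhex-3-en-1-ol, via alkenylalane 20 (not isolated), via lithium alanate 21 (not isolated)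
Conditions: Me3Al, Cp2ZrCl2 (0.25 equiv), CH2Cl2, 23 °C; volatiles off, hexane; n-BuLi, −78 → 0 °C; oxirane, THF, −78 → 23 °C
Reagents that add atoms: trimethylaluminium, C[Al](C)C; oxirane, C1CO1
Why: Negishi carboalumination as in step 9, conversion of the alkenylalane into the more nucleophilic alanate and opening of oxirane by its alkenyl group with retention should give the (E)-homoallylic alcohol.

Step 11
Reactants: 22 (3E)-6-[(tert-butyldimethylsilyl)oxy]-4-methylhex-3-en-1-ol
Product: 23 tert-butyl{[(3E)-6-iodo-3-methylhex-3-en-1-yl]oxy}dimethylsilane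
Conditions: I2, PPh3, imidazole, CH2Cl2, 0 → 23 °C
Reagents that add atoms: iodine, II
Why: Appel-type iodination of the primary alcohol by SN2 displacement should give the iodide without touching the silyl ether or the alkene.

Step 12
Reactants: 23 tert-butyl{[(3E)-6-iodo-3-methylhex-3-en-1-yl]oxy}dimethylsilane; 24 4-bromofuran-2(5H)-one
Product: 26 4-{(3E)-6-[(tert-butyldimethylsilyl)oxy]-4-methylhex-3-en-1-yl}furan-2(5H)-one, via alkylzinc iodide 25 (not isolated)
Conditions: Zn dust, LiCl, THF, 30 °C; then 24, Pd(OAc)2 (2 mol %), SPhos (4 mol %), THF, 23 °C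
Reagents that add atoms: none
Why: Direct zinc insertion into the primary iodide and palladium-catalysed Negishi coupling of the alkylzinc with the vinylogous acyl bromide should join the chain to C4 of the butenolide; alkylzinc halides tolerate the lactone.

Step 13
Reactants: 26 4-{(3E)-6-[(tert-butyldimethylsilyl)oxy]-4-methylhex-3-en-1-yl}furan-2(5H)-one
Product: 27 4-[(3E)-6-bromo-4-methylhex-3-en-1-yl]furan-2(5H)-one
Conditions: Ph3PBr2, CH2Cl2, 0 → 23 °C
Reagents that add atoms: triphenylphosphine dibromide, BrP(Br)(c1ccccc1)(c1ccccc1)c1ccccc1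
Why: The same direct silyl ether → bromide exchange as in step 7 (Appel-type bromination) is neutral and should spare the base-sensitive butenolide.

Step 14
Reactants: 27 4-[(3E)-6-bromo-4-methylhex-3-en-1-yl]furan-2(5H)-one; 18 (5R,6R)-6-[(3E)-4-iodo-3-methylbut-3-en-1-yl]-1,5,6-trimethylcyclohex-1-ene
Product: 29 4-{(3E,7E)-4,8-dimethyl-10-[(1R,6R)-1,2,6-trimethylcyclohex-2-en-1-yl]deca-3,7-dien-1-yl}furan-2(5H)-one, via alkylzinc bromide 28 (not isolated)
Conditions: Zn dust, LiCl, THF, 50 °C; then 18, PdCl2(dppf) (5 mol %), THF, 23 → 45 °C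
Reagents that add atoms: none
Why: Zinc insertion into the primary bromide and Negishi coupling of the alkylzinc with the alkenyl iodide should proceed with retention of the (E)-geometry and complete the skeleton; the organozinc is too weakly basic and nucleophilic to attack the butenolide.

## Compound list

1 | 3-acetyloxolan-2-one (α-acetyl-γ-butyrolactone) | CC(=O)C1CCOC1=O | starting material
2 | rac-3-acetyl-3-methyloxolan-2-one | CC(=O)C1(C)CCOC1=O | intermediate
3 | rac-2-acetyl-4-hydroxy-2-methylbutanoic acid (not isolated) | CC(=O)C(C)(CCO)C(=O)O | intermediate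
4 | rac-5-hydroxy-3-methylpentan-2-one (not isolated) | CC(=O)C(C)CCO | intermediate
5 | 2,3-dimethyl-4,5-dihydrofuran | CC1=C(C)CCO1 | intermediate
6 | (E)-but-2-enal (crotonaldehyde) | C/C=C/C=O | starting material
7 | (3aR,4R,7aS)-3a,4,7a-trimethyl-2,3,3a,7a-tetrahydro-4H-furo[2,3-b]pyran (not isolated) | C[C@@H]1C=CO[C@]2(C)OCC[C@]12C | intermediate
8 | (3R,4R)-4-acetyl-6-hydroxy-3,4-dimethylhexanal (not isolated) | O=CC[C@@H](C)[C@@](C)(CCO)C(C)=O | intermediate
9 | (2R,3R)-5-hydroxy-2-(2-hydroxyethyl)-2,3-dimethylcyclohexan-1-one, both C5 epimers (not isolated) | O=C1CC(O)C[C@@H](C)[C@@]1(C)CCO | intermediate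
10 | (5R,6R)-6-(2-hydroxyethyl)-5,6-dimethylcyclohex-2-en-1-one | O=C1C=CC[C@@H](C)[C@@]1(C)CCO | intermediate
11 | (5R,6R)-6-{2-[(tert-butyldimethylsilyl)oxy]ethyl}-5,6-dimethylcyclohex-2-en-1-one | O=C1C=CC[C@@H](C)[C@@]1(C)CCO[Si](C)(C)C(C)(C)C | intermediate
12 | lithium (5R,6R)-6-{2-[(tert-butyldimethylsilyl)oxy]ethyl}-5,6-dimethylcyclohex-1-en-1-olate (not isolated) | [Li]OC1=CCC[C@@H](C)[C@@]1(C)CCO[Si](C)(C)C(C)(C)C | intermediate
13 | (5R,6R)-6-{2-[(tert-butyldimethylsilyl)oxy]ethyl}-5,6-dimethylcyclohex-1-en-1-yl trifluoromethanesulfonate | O=S(=O)(OC1=CCC[C@@H](C)[C@@]1(C)CCO[Si](C)(C)C(C)(C)C)C(F)(F)F | intermediate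
14 | tert-butyldimethyl{2-[(1R,6R)-1,2,6-trimethylcyclohex-2-en-1-yl]ethoxy}silane | CC1=CCC[C@@H](C)[C@@]1(C)CCO[Si](C)(C)C(C)(C)C | intermediate
15 | (5R,6R)-6-(2-bromoethyl)-1,5,6-trimethylcyclohex-1-ene | CC1=CCC[C@@H](C)[C@@]1(C)CCBr | intermediate
16 | (5R,6R)-6-(but-3-yn-1-yl)-1,5,6-trimethylcyclohex-1-ene | CC1=CCC[C@@H](C)[C@@]1(C)CCC#C | intermediate
17 | dimethyl{(1E)-2-methyl-4-[(1R,6R)-1,2,6-trimethylcyclohex-2-en-1-yl]but-1-en-1-yl}alane (not isolated) | CC1=CCC[C@@H](C)[C@@]1(C)CC/C(C)=C/[Al](C)C | intermediate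
18 | (5R,6R)-6-[(3E)-4-iodo-3-methylbut-3-en-1-yl]-1,5,6-trimethylcyclohex-1-ene | CC1=CCC[C@@H](C)[C@@]1(C)CC/C(C)=C/I | intermediate
19 | tert-butyl(but-3-yn-1-yloxy)dimethylsilane | C#CCCO[Si](C)(C)C(C)(C)C | starting material
20 | {(1E)-4-[(tert-butyldimethylsilyl)oxy]-2-methylbut-1-en-1-yl}dimethylalane (not isolated) | CC(C)(C)[Si](C)(C)OCC/C(C)=C/[Al](C)C | intermediate
21 | lithium butyl{(1E)-4-[(tert-butyldimethylsilyl)oxy]-2-methylbut-1-en-1-yl}dimethylalanate (not isolated) | CC(C)(C)[Si](C)(C)OCC/C(C)=C/[Al-](C)(C)CCCC.[Li+] | intermediate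
22 | (3E)-6-[(tert-butyldimethylsilyl)oxy]-4-methylhex-3-en-1-ol | CC(C)(C)[Si](C)(C)OCC/C(C)=C/CCO | intermediate
23 | tert-butyl{[(3E)-6-iodo-3-methylhex-3-en-1-yl]oxy}dimethylsilane | CC(C)(C)[Si](C)(C)OCC/C(C)=C/CCI | intermediate
24 | 4-bromofuran-2(5H)-one | BrC1=CC(=O)OC1 | starting material
25 | {(3E)-6-[(tert-butyldimethylsilyl)oxy]-4-methylhex-3-en-1-yl}iodozinc (not isolated) | CC(C)(C)[Si](C)(C)OCC/C(C)=C/CC[Zn]I | intermediate
26 | 4-{(3E)-6-[(tert-butyldimethylsilyl)oxy]-4-methylhex-3-en-1-yl}furan-2(5H)-one | CC(C)(C)[Si](C)(C)OCC/C(C)=C/CCC1=CC(=O)OC1 | intermediate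
27 | 4-[(3E)-6-bromo-4-methylhex-3-en-1-yl]furan-2(5H)-one | BrCC/C(C)=C/CCC1=CC(=O)OC1 | intermediate
28 | bromo[(3E)-3-methyl-6-(5-oxo-2,5-dihydrofuran-3-yl)hex-3-en-1-yl]zinc (not isolated) | Br[Zn]CC/C(C)=C/CCC1=CC(=O)OC1 | intermediate
29 | 4-{(3E,7E)-4,8-dimethyl-10-[(1R,6R)-1,2,6-trimethylcyclohex-2-en-1-yl]deca-3,7-dien-1-yl}furan-2(5H)-one | CC1=CCC[C@@H](C)[C@@]1(C)CC/C(C)=C/CC/C(C)=C/CCC1=CC(=O)OC1 | target

## Step count and risks

Total step count: 14. Longest linear sequence: 10 steps (steps 1–9 and 14); the chain branch (steps 10–13) joins at step 14.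

Steps most likely to fail:

1. Step 3 (Proposed new method). The tetrasubstituted enol ether may add too slowly to the bound enal, the Lewis acid may isomerise it to the exocyclic enol ether before it reacts, or endo/exo and facial selectivity may be poor. The fallback uses known chemistry, sets out from 1 and 6 and returns to the route at 11. Conjugate addition of 1 to 6 under iminium catalysis by (S)-2-[diphenyl(trimethylsilyloxy)methyl]pyrrolidine (10 mol %, toluene, 23 °C) should give (3R)-3-(3-acetyl-2-oxooxolan-3-yl)butanal F1, not isolated; the catalyst shields the Si face of the β-carbon of 6, so the donor adds to the Re face. TsOH·H2O in toluene at 80 °C should close F1 by aldol condensation to the spiro lactone (10R)-10-methyl-2-oxaspiro[4.5]dec-7-ene-1,6-dione F2. Hot dilute H2SO4 in dioxane should open the lactone to (6R)-1-(2-hydroxyethyl)-6-methyl-2-oxocyclohex-3-ene-1-carboxylic acid F3, not isolated, which loses CO2 to (5R)-6-(2-hydroxyethyl)-5-methylcyclohex-2-en-1-one F4. TBSCl and imidazole give (5R)-6-{2-[(tert-butyldimethylsilyl)oxy]ethyl}-5-methylcyclohex-2-en-1-one F5. LDA (THF, −78 °C) should form lithium (3R)-2-{2-[(tert-butyldimethylsilyl)oxy]ethyl}-3-methylcyclohexa-1,5-dien-1-olate F6, which MeI should methylate at C6 anti to the C5 methyl group, giving 11. Here the quaternary centre is set by substrate control after the ring is made, at the cost of three extra steps.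

2. Step 14. Zinc insertion into the bromide may be slow or incomplete beside the reduction- and base-sensitive butenolide, and protonation or homocoupling of the organozinc may prevent a clean union of the two advanced fragments. The fallback grows the chain linearly and attaches the butenolide last; it sets out from 18 and returns at 29.
   - Negishi coupling of 18 with bromo[4-(trimethylsilyl)but-3-yn-1-yl]zinc F7 (from commercial 4-bromo-1-(trimethylsilyl)but-1-yne and zinc; PdCl2(dppf), THF) should give trimethyl{(5E)-6-methyl-8-[(1R,6R)-1,2,6-trimethylcyclohex-2-en-1-yl]oct-5-en-1-yn-1-yl}silane F8.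
   - K2CO3 in MeOH should free (5R,6R)-1,5,6-trimethyl-6-[(3E)-3-methyloct-3-en-7-yn-1-yl]cyclohex-1-ene F9.
   - Negishi carboalumination (Me3Al, Cp2ZrCl2) should give {(1E,5E)-2,6-dimethyl-8-[(1R,6R)-1,2,6-trimethylcyclohex-2-en-1-yl]octa-1,5-dien-1-yl}dimethylalane F10, n-BuLi its lithium butyl alanate F11, and oxirane (3E,7E)-4,8-dimethyl-10-[(1R,6R)-1,2,6-trimethylcyclohex-2-en-1-yl]deca-3,7-dien-1-ol F12.
   - I2, PPh3 and imidazole give (5R,6R)-6-[(3E,7E)-10-iodo-3,7-dimethyldeca-3,7-dien-1-yl]-1,5,6-trimethylcyclohex-1-ene F13; zinc insertion (Zn, LiCl, THF) gives {(3E,7E)-4,8-dimethyl-10-[(1R,6R)-1,2,6-trimethylcyclohex-2-en-1-yl]deca-3,7-dien-1-yl}iodozinc F14; Negishi coupling with 24 (Pd(OAc)2, SPhos) gives 29.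

3. Step 12. Conjugate addition–elimination, reduction or homocoupling at the vinylogous acyl bromide, or slow transmetalation, may lower the coupling efficiency. The fallback builds the butenolide ring de novo; it sets out from 23 and returns at 26. Magnesium turnings in THF should give {(3E)-6-[(tert-butyldimethylsilyl)oxy]-4-methylhex-3-en-1-yl}magnesium iodide F15. Copper-catalysed anti-carbomagnesiation (CuI, 10 mol %) of prop-2-yn-1-ol, pre-metallated with EtMgBr, should give the cyclic alkenylmagnesium alkoxide 4-{(3E)-6-[(tert-butyldimethylsilyl)oxy]-4-methylhex-3-en-1-yl}-2,5-dihydro-1,2-oxamagnesole F16, with the new alkyl group on the carbon that bears CH2O. CO2 followed by mild acidic work-up (1 M aq HCl) carboxylates the alkenyl carbon and closes the lactone to 26.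

## Further compounds

F1 | step 3 | (3R)-3-(3-acetyl-2-oxooxolan-3-yl)butanal (both epimers at the quaternary carbon) | O=CC[C@@H](C)C1(C(C)=O)CCOC1=O
F2 | step 3 | (10R)-10-methyl-2-oxaspiro[4.5]dec-7-ene-1,6-dione (both spiro epimers) | O=C1C=CC[C@@H](C)C12CCOC2=O
F3 | step 3 | (6R)-1-(2-hydroxyethyl)-6-methyl-2-oxocyclohex-3-ene-1-carboxylic acid (both C1 epimers) | O=C1C=CC[C@@H](C)C1(CCO)C(=O)O
F4 | step 3 | (5R)-6-(2-hydroxyethyl)-5-methylcyclohex-2-en-1-one (both C6 epimers) | O=C1C=CC[C@@H](C)C1CCO
F5 | step 3 | (5R)-6-{2-[(tert-butyldimethylsilyl)oxy]ethyl}-5-methylcyclohex-2-en-1-one (both C6 epimers) | O=C1C=CC[C@@H](C)C1CCO[Si](C)(C)C(C)(C)C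
F6 | step 3 | lithium (3R)-2-{2-[(tert-butyldimethylsilyl)oxy]ethyl}-3-methylcyclohexa-1,5-dien-1-olate | [Li]OC1=C(CCO[Si](C)(C)C(C)(C)C)[C@H](C)CC=C1
F7 | step 14 | bromo[4-(trimethylsilyl)but-3-yn-1-yl]zinc | C[Si](C)(C)C#CCC[Zn]Br
F8 | step 14 | trimethyl{(5E)-6-methyl-8-[(1R,6R)-1,2,6-trimethylcyclohex-2-en-1-yl]oct-5-en-1-yn-1-yl}silane | CC1=CCC[C@@H](C)[C@@]1(C)CC/C(C)=C/CCC#C[Si](C)(C)C
F9 | step 14 | (5R,6R)-1,5,6-trimethyl-6-[(3E)-3-methyloct-3-en-7-yn-1-yl]cyclohex-1-ene | CC1=CCC[C@@H](C)[C@@]1(C)CC/C(C)=C/CCC#C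
F10 | step 14 | {(1E,5E)-2,6-dimethyl-8-[(1R,6R)-1,2,6-trimethylcyclohex-2-en-1-yl]octa-1,5-dien-1-yl}dimethylalane | CC1=CCC[C@@H](C)[C@@]1(C)CC/C(C)=C/CC/C(C)=C/[Al](C)C
F11 | step 14 | lithium butyl{(1E,5E)-2,6-dimethyl-8-[(1R,6R)-1,2,6-trimethylcyclohex-2-en-1-yl]octa-1,5-dien-1-yl}dimethylalanate | CC1=CCC[C@@H](C)[C@@]1(C)CC/C(C)=C/CC/C(C)=C/[Al-](C)(C)CCCC.[Li+]
F12 | step 14 | (3E,7E)-4,8-dimethyl-10-[(1R,6R)-1,2,6-trimethylcyclohex-2-en-1-yl]deca-3,7-dien-1-ol | CC1=CCC[C@@H](C)[C@@]1(C)CC/C(C)=C/CC/C(C)=C/CCO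
F13 | step 14 | (5R,6R)-6-[(3E,7E)-10-iodo-3,7-dimethyldeca-3,7-dien-1-yl]-1,5,6-trimethylcyclohex-1-ene | CC1=CCC[C@@H](C)[C@@]1(C)CC/C(C)=C/CC/C(C)=C/CCI
F14 | step 14 | {(3E,7E)-4,8-dimethyl-10-[(1R,6R)-1,2,6-trimethylcyclohex-2-en-1-yl]deca-3,7-dien-1-yl}iodozinc | CC1=CCC[C@@H](C)[C@@]1(C)CC/C(C)=C/CC/C(C)=C/CC[Zn]I
F15 | step 12 | {(3E)-6-[(tert-butyldimethylsilyl)oxy]-4-methylhex-3-en-1-yl}magnesium iodide | CC(C)(C)[Si](C)(C)OCC/C(C)=C/CC[Mg]I
F16 | step 12 | 4-{(3E)-6-[(tert-butyldimethylsilyl)oxy]-4-methylhex-3-en-1-yl}-2,5-dihydro-1,2-oxamagnesole | CC(C)(C)[Si](C)(C)OCC/C(C)=C/CCC1=C[Mg]OC1
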